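The benzene ring of the tetrahydroisoquinoline (C4a, C5, C6, C7, C8, C8a) is built last, onto a finished chiral tetrahydropyridine. That ring is a resorcinol diether with meta oxygens on C6 and C8, an unsubstituted C7 and an aryl group on C5. This is the pattern produced when an aryl(alkenyl)ketene combines with an alkoxyalkyne. Irradiating an α-naphthyl α-diazo ketone with methoxyethyne, then warming, forms C4a–C5, C5–C6, C7–C8 and C8–C8a in one operation, so the hindered C5–C1′ bond needs no cross-coupling. The precursor is an N-Boc (2S)-2-methyl-1,2,3,6-tetrahydropyridine bearing the diazo(naphthyl)acetyl group on C4. Its C4=C5 bond is placed by conjugate reduction and enolate triflation, not by ketone enolisation.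

Key step: step 16

Assumption: the SMILES defines only C3. The C5–C1′ axis is rotationally hindered, so 33–36 are expected as two atropisomeric diastereomers that both fit the given structure and can be separated by HPLC at 36 if one rotamer is wanted.

Numbering: isoquinoline numbers for the bicyclic compounds, primed numbers for naphthalene atoms, pyridine numbers for the monocyclic heterocycles.

Step 1
Reactants: 1 2-bromo-5-methoxybenzaldehyde; 2 diethyl succinate
Product: 3 (E)-4-(2-bromo-5-methoxyphenyl)-3-(ethoxycarbonyl)but-3-enoic acid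
Conditions: KOt-Bu, t-BuOH, reflux; then aq HCl
Reagents that add atoms: none
Why: Stobbe condensation: the succinate enolate adds to the aldehyde, the alkoxide lactonises, and base-induced ring opening gives the (E)-alkylidene half-ester, whose aryl group lies cis to CH2CO2H as the next ring closure demands.

Step 2
Reactants: 3 (E)-4-(2-bromo-5-methoxyphenyl)-3-(ethoxycarbonyl)but-3-enoic acid
Product: 4 ethyl 4-acetoxy-8-bromo-5-methoxynaphthalene-2-carboxylate
Conditions: Ac2O, NaOAc, reflux
Reagents that add atoms: acetic anhydride, CC(=O)OC(C)=O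
Why: Intramolecular Friedel–Crafts acylation through the mixed anhydride can only strike the free ortho carbon, which the neighbouring methoxy group activates while bromine blocks the other one, and the naphthol tautomer is captured as its acetate.

Step 3
Reactants: 4 ethyl 4-acetoxy-8-bromo-5-methoxynaphthalene-2-carboxylate
Product: 6 ethyl 8-bromo-4,5-dimethoxynaphthalene-2-carboxylate, via naphthol 5 (not isolated)
Conditions: K2CO3, EtOH, rt; evaporate; MeI, K2CO3, DMF, rt
Reagents that add atoms: iodomethane, CI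
Why: Carbonate-mediated ethanolysis cleaves the aryl acetate far faster than the conjugated ethyl ester (which ethanol cannot alter), and the naphtholate then undergoes Williamson O-methylation.

Step 4
Reactants: 6 ethyl 8-bromo-4,5-dimethoxynaphthalene-2-carboxylate
Product: 7 (8-bromo-4,5-dimethoxynaphthalen-2-yl)methanol
Conditions: LiAlH4, THF, 0 °C
Reagents that add atoms: none
Why: Standard hydride reduction of an aromatic ester to the benzylic alcohol, at a temperature where the aryl bromide is not attacked.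

Step 5
Reactants: 7 (8-bromo-4,5-dimethoxynaphthalen-2-yl)methanol
Product: 9 1-bromo-4,5-dimethoxy-7-methylnaphthalene, via mesylate 8 (not isolated)
Conditions: MsCl, Et3N, CH2Cl2, 0 °C; crude 8, LiBHEt3, THF, 0 °C to rt
Reagents that add atoms: none
Why: Sulfonylation followed by SN2 displacement with a powerful borohydride deoxygenates the primary benzylic position and spares the C–Br bond that hydrogenolysis would cleave.

Step 6
Reactants: 9 1-bromo-4,5-dimethoxy-7-methylnaphthalene; 10 (E)-2-(2-ethoxyethenyl)-4,4,5,5-tetramethyl-1,3,2-dioxaborolane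
Product: 12 2-(4,5-dimethoxy-7-methylnaphthalen-1-yl)acetaldehyde, via styryl ether 11 (not isolated)
Conditions: Pd(OAc)2 (3 mol %), SPhos, K3PO4, dioxane–H2O, 80 °C; crude 11, 2 M HCl, THF, rt; used at once
Reagents that add atoms: water, O
Why: Suzuki–Miyaura coupling with an electron-rich biarylphosphine handles the peri-hindered, electron-rich bromide, and protonation of the styryl ether at the benzylic carbon followed by loss of ethanol unmasks the aldehyde.

Step 7
Reactants: 13 (3S)-3-[(tert-butoxycarbonyl)amino]butanoic acid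
Product: 15 tert-butyl N-[(2S)-4-[methoxy(methyl)amino]-4-oxobutan-2-yl]carbamate, via acyl imidazolide 14 (not isolated)
Conditions: 1,1′-carbonyldiimidazole, CH2Cl2, rt; then MeNHOMe·HCl, rt
Reagents that add atoms: N,O-dimethylhydroxylamine hydrochloride, CNOC.Cl
Why: Acyl imidazolide activation and aminolysis give the Weinreb amide, the stereocentre (the future C3, taken from the chiral pool) being β to the carbonyl group and therefore not at risk.

Step 8
Reactants: 15 tert-butyl N-[(2S)-4-[methoxy(methyl)amino]-4-oxobutan-2-yl]carbamate; 16 ethynylmagnesium bromide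
Product: 17 tert-butyl N-[(2S)-4-oxohex-5-yn-2-yl]carbamate
Conditions: 16 (3 equiv), THF, 0 °C to rt; inverse quench into cold 1 M HCl
Reagents that add atoms: none
Why: Weinreb ketone synthesis: the chelated tetrahedral adduct prevents double addition, one equivalent of the Grignard reagent is sacrificed to N–H, and the acidic inverse quench protonates the released hydroxylamine before it can add to the ynone.

Step 9
Reactants: 17 tert-butyl N-[(2S)-4-oxohex-5-yn-2-yl]carbamate
Product: 19 (2S)-2-methyl-2,3-dihydro-1H-pyridin-4-one, via chloroenone ammonium salt 18 (not isolated)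
Conditions: 4 M HCl in dioxane, rt; evaporate; K2CO3, MeOH, rt
Reagents that add atoms: none
Why: HCl removes the carbamate and adds across the ynone, and after neutralisation the free amine displaces chloride by 6-endo addition–elimination to the cyclic vinylogous amide, a sequence in which no bond to the stereocentre is broken.

Step 10
Reactants: 19 (2S)-2-methyl-2,3-dihydro-1H-pyridin-4-one
Product: 20 tert-butyl (2S)-2-methyl-4-oxo-2,3-dihydropyridine-1-carboxylate
Conditions: Boc2O, DMAP (10 mol %), MeCN, rt
Reagents that add atoms: di-tert-butyl dicarbonate, CC(C)(C)OC(=O)OC(=O)OC(C)(C)C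
Why: DMAP-catalysed acylation of the vinylogous amide nitrogen restores the carbamate, which activates the enaminone for conjugate reduction and later shields the nitrogen from the ketene.

Step 11
Reactants: 20 tert-butyl (2S)-2-methyl-4-oxo-2,3-dihydropyridine-1-carboxylate
Product: 22 tert-butyl (2S)-2-methyl-4-(trifluoromethylsulfonyloxy)-3,6-dihydro-2H-pyridine-1-carboxylate, via lithium enolate 21 (not isolated)
Conditions: LiBH(s-Bu)3, THF, −78 °C; then N-(5-chloropyridin-2-yl)bis(trifluoromethanesulfonimide), −78 °C to rt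
Reagents that add atoms: N-(5-chloropyridin-2-yl)bis(trifluoromethanesulfonimide), FC(F)(F)S(=O)(=O)N(c1ccc(Cl)cn1)S(=O)(=O)C(F)(F)F
Why: Conjugate hydride delivery to C6 of the N-acyl enaminone creates the enolate exclusively between C4 and C5 and O-triflation fixes it there, which deprotonation of the saturated 2-methyl-4-piperidinone could not guarantee because C3 and C5 are both methylene groups.

Step 12
Reactants: 22 tert-butyl (2S)-2-methyl-4-(trifluoromethylsulfonyloxy)-3,6-dihydro-2H-pyridine-1-carboxylate; 12 2-(4,5-dimethoxy-7-methylnaphthalen-1-yl)acetaldehyde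
Product: 23 tert-butyl (2S)-4-[2-(4,5-dimethoxy-7-methylnaphthalen-1-yl)-1-hydroxyethyl]-2-methyl-3,6-dihydro-2H-pyridine-1-carboxylate (both carbinol epimers)
Conditions: CrCl2 (4 equiv), NiCl2 (2 mol %), DMF, rt
Reagents that add atoms: none
Why: Nozaki–Hiyama–Kishi coupling: zerovalent nickel inserts into the C–OTf bond, transmetalation gives a non-basic alkenyl species of trivalent chromium that adds to the enolisable aldehyde without deprotonating it, and the new carbinol centre, formed without control, is erased in step 13.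

Step 13
Reactants: 23 tert-butyl (2S)-4-[2-(4,5-dimethoxy-7-methylnaphthalen-1-yl)-1-hydroxyethyl]-2-methyl-3,6-dihydro-2H-pyridine-1-carboxylate
Product: 24 tert-butyl (2S)-4-[2-(4,5-dimethoxy-7-methylnaphthalen-1-yl)acetyl]-2-methyl-3,6-dihydro-2H-pyridine-1-carboxylate
Conditions: Dess–Martin periodinane, CH2Cl2, 0 °C to rt
Reagents that add atoms: none
Why: Neutral hypervalent-iodine (Dess–Martin) oxidation converts the allylic alcohol into the enone without moving the double bond or touching the electron-rich naphthalene.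

Step 14
Reactants: 24 tert-butyl (2S)-4-[2-(4,5-dimethoxy-7-methylnaphthalen-1-yl)acetyl]-2-methyl-3,6-dihydro-2H-pyridine-1-carboxylate
Product: 25 tert-butyl (2S)-4-[2-diazo-2-(4,5-dimethoxy-7-methylnaphthalen-1-yl)acetyl]-2-methyl-3,6-dihydro-2H-pyridine-1-carboxylate
Conditions: 4-acetamidobenzenesulfonyl azide, DBU, MeCN, 0 °C to rt, in the dark
Reagents that add atoms: 4-acetamidobenzenesulfonyl azide, CC(=O)Nc1ccc(cc1)S(=O)(=O)N=[N+]=[N-]
Why: Regitz diazo transfer: the methylene group flanked by aryl and carbonyl is by far the most acidic site, so DBU enolises it selectively and the enolate captures the terminal nitrogen of the sulfonyl azide.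

Step 15
Reactants: 26 2-chloro-1,1-dimethoxyethane (chloroacetaldehyde dimethyl acetal)
Product: 28 methoxyethyne, via sodium methoxyethynide 27 (not isolated)
Conditions: NaNH2 (3 equiv), liquid NH3, −33 °C; then cold aq NaCl, distil into a −78 °C trap; kept cold and used as a solution
Reagents that add atoms: none
Why: Double β-elimination (methanol, then HCl) with amide base, as in the standard preparation of alkoxyacetylenes, ends at the acetylide, which water protonates so that the volatile ynol ether can be distilled off.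

Step 16
Reactants: 25 tert-butyl (2S)-4-[2-diazo-2-(4,5-dimethoxy-7-methylnaphthalen-1-yl)acetyl]-2-methyl-3,6-dihydro-2H-pyridine-1-carboxylate; 28 methoxyethyne
Product: 33 tert-butyl (3S)-8-hydroxy-6-methoxy-3-methyl-5-(4,5-dimethoxy-7-methylnaphthalen-1-yl)-3,4-dihydro-1H-isoquinoline-2-carboxylate, via vinylketene 29 (not isolated), via cyclobutenone 30 (not isolated), via dienylketene 31 (not isolated), via cyclohexadienone 32 (not isolated)
Conditions: 28 (5 equiv), ClCH2CH2Cl, blue LEDs (450 nm), 0–5 °C, dry-ice condenser, until N2 evolution ends; then 80 °C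
Reagents that add atoms: none
Why: Light expels N2 from 25 and the alkenyl carbon C4 of the tetrahydropyridine shifts from the carbonyl carbon to the diazo carbon (Wolff rearrangement, C4a–C5), so aryl(alkenyl)ketene 29 already carries the naphthyl group on the future C5. The unsubstituted, nucleophilic carbon of 28 bonds to the ketene carbonyl carbon and the methoxy-bearing carbon to the ketene α-carbon (polar [2+2], C7–C8 and C5–C6), which gives the 4,4-disubstituted cyclobutenone 30. Heating opens 30 reversibly (4π, conrotatory) to dienylketene 31, and 6π disrotatory closure of the ketene carbon onto the ring CH (C8–C8a), followed by enolisation of 32, closes the six-membered carbocycle annulated to the heterocycle. The reaction type is the Danheiser benzannulation in its α-diazo ketone form, and the known thermal conversion of 4,4-diaryl-3-alkoxycyclobutenones into naphthols shows that a fully substituted C4 of the cyclobutenone is tolerated. No stereocentre is formed, C3 is insulated from the reacting π system by the C4 methylene group and cannot epimerise, and the new C5–C1′ axis arises without control. The step needs ynol ether polarity in the [2+2], which the methoxy group dictates, and closure through the alkene rather than through C2′ of the naphthalene, which is secured because ring opening is reversible and only the alkene pathway avoids dearomatisation, while visible light excites the diazo ketone alone and spares the naphthalene and the phenol.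

Step 17
Reactants: 33 tert-butyl (3S)-8-hydroxy-6-methoxy-3-methyl-5-(4,5-dimethoxy-7-methylnaphthalen-1-yl)-3,4-dihydro-1H-isoquinoline-2-carboxylate
Product: 34 tert-butyl (3S)-6,8-dimethoxy-3-methyl-5-(4,5-dimethoxy-7-methylnaphthalen-1-yl)-3,4-dihydro-1H-isoquinoline-2-carboxylate
Conditions: MeI, K2CO3, DMF, rt
Reagents that add atoms: iodomethane, CI
Why: Williamson O-methylation of the only acidic group, the unhindered C8 phenol.

Step 18
Reactants: 34 tert-butyl (3S)-6,8-dimethoxy-3-methyl-5-(4,5-dimethoxy-7-methylnaphthalen-1-yl)-3,4-dihydro-1H-isoquinoline-2-carboxylate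
Product: 36 (3S)-6,8-dimethoxy-3-methyl-5-(4,5-dimethoxy-7-methylnaphthalen-1-yl)-1,2,3,4-tetrahydroisoquinoline, via ammonium trifluoroacetate 35 (not isolated)
Conditions: CF3CO2H, CH2Cl2, 0 °C; then aq NaOH
Reagents that add atoms: none
Why: Acidolysis of the tert-butyl carbamate releases isobutene and CO2, the aryl methyl ethers and C3 are unaffected, and base liberates the secondary amine.

Compound list
1 | 2-bromo-5-methoxybenzaldehyde | COc1ccc(Br)c(C=O)c1 | starting material
2 | diethyl succinate | CCOC(=O)CCC(=O)OCC | starting material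
3 | (E)-4-(2-bromo-5-methoxyphenyl)-3-(ethoxycarbonyl)but-3-enoic acid | CCOC(=O)/C(CC(=O)O)=C/c1cc(OC)ccc1Br | intermediate
4 | ethyl 4-acetoxy-8-bromo-5-methoxynaphthalene-2-carboxylate | CCOC(=O)c1cc(OC(C)=O)c2c(OC)ccc(Br)c2c1 | intermediate
5 | ethyl 8-bromo-4-hydroxy-5-methoxynaphthalene-2-carboxylate (not isolated) | CCOC(=O)c1cc(O)c2c(OC)ccc(Br)c2c1 | intermediate
6 | ethyl 8-bromo-4,5-dimethoxynaphthalene-2-carboxylate | CCOC(=O)c1cc(OC)c2c(OC)ccc(Br)c2c1 | intermediate
7 | (8-bromo-4,5-dimethoxynaphthalen-2-yl)methanol | OCc1cc(OC)c2c(OC)ccc(Br)c2c1 | intermediate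
8 | (8-bromo-4,5-dimethoxynaphthalen-2-yl)methyl methanesulfonate (not isolated) | CS(=O)(=O)OCc1cc(OC)c2c(OC)ccc(Br)c2c1 | intermediate
9 | 1-bromo-4,5-dimethoxy-7-methylnaphthalene | Cc1cc(OC)c2c(OC)ccc(Br)c2c1 | intermediate
10 | (E)-2-(2-ethoxyethenyl)-4,4,5,5-tetramethyl-1,3,2-dioxaborolane | CCO/C=C/B1OC(C)(C)C(C)(C)O1 | starting material
11 | 1-[(E)-2-ethoxyethenyl]-4,5-dimethoxy-7-methylnaphthalene (not isolated) | CCO/C=C/c1ccc(OC)c2c(OC)cc(C)cc12 | intermediate
12 | 2-(4,5-dimethoxy-7-methylnaphthalen-1-yl)acetaldehyde | O=CCc1ccc(OC)c2c(OC)cc(C)cc12 | intermediate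
13 | (3S)-3-[(tert-butoxycarbonyl)amino]butanoic acid | C[C@@H](CC(=O)O)NC(=O)OC(C)(C)C | starting material
14 | tert-butyl N-[(2S)-4-(imidazol-1-yl)-4-oxobutan-2-yl]carbamate (not isolated) | C[C@@H](CC(=O)n1ccnc1)NC(=O)OC(C)(C)C | intermediate
15 | tert-butyl N-[(2S)-4-[methoxy(methyl)amino]-4-oxobutan-2-yl]carbamate | C[C@@H](CC(=O)N(C)OC)NC(=O)OC(C)(C)C | intermediate
16 | ethynylmagnesium bromide | C#C[Mg]Br | starting material
17 | tert-butyl N-[(2S)-4-oxohex-5-yn-2-yl]carbamate | C[C@@H](CC(=O)C#C)NC(=O)OC(C)(C)C | intermediate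
18 | (5S)-5-amino-1-chlorohex-1-en-3-one hydrochloride, alkene isomers (not isolated) | C[C@@H](CC(=O)C=CCl)[NH3+].[Cl-] | intermediate
19 | (2S)-2-methyl-2,3-dihydro-1H-pyridin-4-one | O=C1C=CN[C@@H](C)C1 | intermediate
20 | tert-butyl (2S)-2-methyl-4-oxo-2,3-dihydropyridine-1-carboxylate | O=C1C=CN(C(=O)OC(C)(C)C)[C@@H](C)C1 | intermediate
21 | lithium (2S)-1-(tert-butoxycarbonyl)-2-methyl-3,6-dihydro-2H-pyridin-4-olate (not isolated) | [Li+].[O-]C1=CCN(C(=O)OC(C)(C)C)[C@@H](C)C1 | intermediate
22 | tert-butyl (2S)-2-methyl-4-(trifluoromethylsulfonyloxy)-3,6-dihydro-2H-pyridine-1-carboxylate | O=S(=O)(OC1=CCN(C(=O)OC(C)(C)C)[C@@H](C)C1)C(F)(F)F | intermediate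
23 | tert-butyl (2S)-4-[2-(4,5-dimethoxy-7-methylnaphthalen-1-yl)-1-hydroxyethyl]-2-methyl-3,6-dihydro-2H-pyridine-1-carboxylate, both carbinol epimers | OC(Cc1ccc(OC)c2c(OC)cc(C)cc12)C1=CCN(C(=O)OC(C)(C)C)[C@@H](C)C1 | intermediate
24 | tert-butyl (2S)-4-[2-(4,5-dimethoxy-7-methylnaphthalen-1-yl)acetyl]-2-methyl-3,6-dihydro-2H-pyridine-1-carboxylate | O=C(Cc1ccc(OC)c2c(OC)cc(C)cc12)C1=CCN(C(=O)OC(C)(C)C)[C@@H](C)C1 | intermediate
25 | tert-butyl (2S)-4-[2-diazo-2-(4,5-dimethoxy-7-methylnaphthalen-1-yl)acetyl]-2-methyl-3,6-dihydro-2H-pyridine-1-carboxylate | [N-]=[N+]=C(C(=O)C1=CCN(C(=O)OC(C)(C)C)[C@@H](C)C1)c1ccc(OC)c2c(OC)cc(C)cc12 | intermediate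
26 | 2-chloro-1,1-dimethoxyethane | COC(CCl)OC | starting material
27 | sodium methoxyethynide (not isolated) | [Na+].[C-]#COC | intermediate
28 | methoxyethyne | COC#C | intermediate
29 | tert-butyl (2S)-4-[1-(4,5-dimethoxy-7-methylnaphthalen-1-yl)-2-oxoethenyl]-2-methyl-3,6-dihydro-2H-pyridine-1-carboxylate (not isolated) | O=C=C(C1=CCN(C(=O)OC(C)(C)C)[C@@H](C)C1)c1ccc(OC)c2c(OC)cc(C)cc12 | intermediate
30 | tert-butyl (2S)-4-[1-(4,5-dimethoxy-7-methylnaphthalen-1-yl)-2-methoxy-4-oxocyclobut-2-en-1-yl]-2-methyl-3,6-dihydro-2H-pyridine-1-carboxylate, both epimers at the quaternary carbon (not isolated) | COC1=CC(=O)C1(C2=CCN(C(=O)OC(C)(C)C)[C@@H](C)C2)c2ccc(OC)c3c(OC)cc(C)cc23 | intermediate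
31 | tert-butyl (2S)-4-[1-(4,5-dimethoxy-7-methylnaphthalen-1-yl)-2-methoxy-4-oxobuta-1,3-dienyl]-2-methyl-3,6-dihydro-2H-pyridine-1-carboxylate, ketenyl carbon cis to the tetrahydropyridinyl group (not isolated) | O=C=C/C(OC)=C(\C1=CCN(C(=O)OC(C)(C)C)[C@@H](C)C1)c1ccc(OC)c2c(OC)cc(C)cc12 | intermediate
32 | tert-butyl (3S)-5-(4,5-dimethoxy-7-methylnaphthalen-1-yl)-6-methoxy-3-methyl-8-oxo-1,3,4,8a-tetrahydroisoquinoline-2-carboxylate, C8a undefined (not isolated) | O=C1C=C(OC)C(c2ccc(OC)c3c(OC)cc(C)cc23)=C2C[C@H](C)N(C(=O)OC(C)(C)C)CC12 | intermediate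
33 | tert-butyl (3S)-8-hydroxy-6-methoxy-3-methyl-5-(4,5-dimethoxy-7-methylnaphthalen-1-yl)-3,4-dihydro-1H-isoquinoline-2-carboxylate | Oc1cc(OC)c(-c2ccc(OC)c3c(OC)cc(C)cc23)c2c1CN(C(=O)OC(C)(C)C)[C@@H](C)C2 | intermediate
34 | tert-butyl (3S)-6,8-dimethoxy-3-methyl-5-(4,5-dimethoxy-7-methylnaphthalen-1-yl)-3,4-dihydro-1H-isoquinoline-2-carboxylate | COc1cc(OC)c(-c2ccc(OC)c3c(OC)cc(C)cc23)c2c1CN(C(=O)OC(C)(C)C)[C@@H](C)C2 | intermediate
35 | (3S)-6,8-dimethoxy-3-methyl-5-(4,5-dimethoxy-7-methylnaphthalen-1-yl)-1,2,3,4-tetrahydroisoquinolinium trifluoroacetate (not isolated) | COc1cc(OC)c(-c2ccc(OC)c3c(OC)cc(C)cc23)c2c1C[NH2+][C@@H](C)C2.[O-]C(=O)C(F)(F)F | intermediate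
36 | (3S)-6,8-dimethoxy-3-methyl-5-(4,5-dimethoxy-7-methylnaphthalen-1-yl)-1,2,3,4-tetrahydroisoquinoline | COc1cc(OC)c(-c2ccc(OC)c3c(OC)cc(C)cc23)c2c1CN[C@@H](C)C2 | target

Total step count: 18. Longest linear sequence: 12 steps (1–6, 12–14, 16–18).

Steps most likely to fail

1. Step 16.
- What may go wrong: the photogenerated acylcarbene may be intercepted by the electron-rich alkyne before the alkenyl group migrates. The hindered ketene may dimerise faster than it cycloadds to a volatile partner. Electrocyclic closure may run through C2′ of the naphthalene.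
- Fallback, from 9 back to 34: the carbocycle is taken from an arene and the C5–C1′ bond is made by cross-coupling. Miyaura borylation of 9 (bis(pinacolato)diboron, PdCl2(dppf), KOAc, dioxane, 90 °C) should give 2-(4,5-dimethoxy-7-methylnaphthalen-1-yl)-4,4,5,5-tetramethyl-1,3,2-dioxaborolane F1. In parallel, commercial tert-butyl (2S)-2-methylaziridine-1-carboxylate is opened at its CH2 carbon by 3,5-dimethoxyphenylmagnesium bromide (CuI cat., THF, −30 °C) to tert-butyl N-[(2S)-1-(3,5-dimethoxyphenyl)propan-2-yl]carbamate F2. CF3CO2H then liberates (2S)-1-(3,5-dimethoxyphenyl)propan-2-amine F3. A Pictet–Spengler reaction with aqueous formaldehyde closes (3S)-6,8-dimethoxy-3-methyl-1,2,3,4-tetrahydroisoquinoline F4. Boc2O gives tert-butyl (3S)-6,8-dimethoxy-3-methyl-3,4-dihydro-1H-isoquinoline-2-carboxylate F5. N-Iodosuccinimide in MeCN iodinates C5, which is para to the C8 methoxy group and less crowded than C7, to tert-butyl (3S)-5-iodo-6,8-dimethoxy-3-methyl-3,4-dihydro-1H-isoquinoline-2-carboxylate F6. Suzuki–Miyaura coupling of F1 and F6 (Pd(OAc)2, SPhos, K3PO4, toluene–H2O, 100 °C) rejoins the route at 34.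

2. Step 12.
- What may go wrong: self-condensation of the arylacetaldehyde on the Lewis-acidic chromium salts and reductive homocoupling of the triflate may outrun the addition.
- Fallback, from 22 and 9 back to 24: the disconnection moves from the carbinol bond to the aryl–CH2 bond. Stille coupling of 22 with tributyl(1-ethoxyvinyl)stannane (Pd(PPh3)4, LiCl, THF, reflux) should give tert-butyl (2S)-4-(1-ethoxyethenyl)-2-methyl-3,6-dihydro-2H-pyridine-1-carboxylate F7. Treatment with 1 M HCl hydrolyses it to tert-butyl (2S)-4-acetyl-2-methyl-3,6-dihydro-2H-pyridine-1-carboxylate F8. Palladium-catalysed α-arylation of the methyl ketone with 9 (Pd(OAc)2, XPhos, K3PO4, toluene, 80 °C) leads directly to 24, which also makes steps 6 and 13 unnecessary.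

3. Step 14.
- What may go wrong: capture of the azide by the peri-hindered enolate may be slow enough for the amidine base to shift the ring double bond towards nitrogen.
- Fallback, from 24 back to 25: direct transfer is replaced by deacylative transfer. Kinetic enolisation of 24 (LiN(SiMe3)2, THF, −78 °C) and acylation with 2,2,2-trifluoroethyl trifluoroacetate should give tert-butyl (2S)-4-[2-(4,5-dimethoxy-7-methylnaphthalen-1-yl)-4,4,4-trifluoro-3-oxobutanoyl]-2-methyl-3,6-dihydro-2H-pyridine-1-carboxylate F9. This reacts with methanesulfonyl azide under mild conditions (Et3N, H2O, MeCN, rt), losing the trifluoroacetyl group to give 25.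

Further compounds
F1 | step 16 | 2-(4,5-dimethoxy-7-methylnaphthalen-1-yl)-4,4,5,5-tetramethyl-1,3,2-dioxaborolane | Cc1cc(OC)c2c(OC)ccc(B3OC(C)(C)C(C)(C)O3)c2c1
F2 | step 16 | tert-butyl N-[(2S)-1-(3,5-dimethoxyphenyl)propan-2-yl]carbamate | COc1cc(OC)cc(C[C@H](C)NC(=O)OC(C)(C)C)c1
F3 | step 16 | (2S)-1-(3,5-dimethoxyphenyl)propan-2-amine | COc1cc(OC)cc(C[C@H](C)N)c1
F4 | step 16 | (3S)-6,8-dimethoxy-3-methyl-1,2,3,4-tetrahydroisoquinoline | COc1cc(OC)c2c(c1)C[C@H](C)NC2
F5 | step 16 | tert-butyl (3S)-6,8-dimethoxy-3-methyl-3,4-dihydro-1H-isoquinoline-2-carboxylate | COc1cc(OC)c2c(c1)C[C@H](C)N(C(=O)OC(C)(C)C)C2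
F6 | step 16 | tert-butyl (3S)-5-iodo-6,8-dimethoxy-3-methyl-3,4-dihydro-1H-isoquinoline-2-carboxylate | COc1cc(OC)c(I)c2c1CN(C(=O)OC(C)(C)C)[C@@H](C)C2
F7 | step 12 | tert-butyl (2S)-4-(1-ethoxyethenyl)-2-methyl-3,6-dihydro-2H-pyridine-1-carboxylate | C=C(OCC)C1=CCN(C(=O)OC(C)(C)C)[C@@H](C)C1
F8 | step 12 | tert-butyl (2S)-4-acetyl-2-methyl-3,6-dihydro-2H-pyridine-1-carboxylate | CC(=O)C1=CCN(C(=O)OC(C)(C)C)[C@@H](C)C1
F9 | step 14 | tert-butyl (2S)-4-[2-(4,5-dimethoxy-7-methylnaphthalen-1-yl)-4,4,4-trifluoro-3-oxobutanoyl]-2-methyl-3,6-dihydro-2H-pyridine-1-carboxylate | O=C(C(C(=O)C(F)(F)F)c1ccc(OC)c2c(OC)cc(C)cc12)C1=CCN(C(=O)OC(C)(C)C)[C@@H](C)C1
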